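**Retrosynthetic overview**

- Feature: O1 of the pyranone ring sits between C8a of the benzo ring and C2. It is the single skeletal atom by which the target exceeds a 1,5-diarylpentane-1,3-dione: C4, C3, C2 and the two side-chain CH2 groups are the five-carbon chain, and the two benzene rings are its end caps.
- Key disconnection: C8a–O1 and O1–C2 are cut together, giving 5-(3-acetoxy-4-methoxyphenyl)-1-(3,4-dimethoxyphenyl)pentane-1,3-dione. In the forward sense, ketone-directed C–H oxygenation and then cyclodehydration retrace what the plant is thought to do with its diarylpentanoid.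
- Diketone: it is cut between C2 and C3 of the chain into 3,4-dimethoxyacetophenone and 3-(3-acetoxy-4-methoxyphenyl)propanoyl chloride. These are joined by soft enolisation, so the acetate rides along from the first step and no protecting-group exchange is needed.
- Ring order: both benzene rings are bought, the pyranone is the only ring made, and the acetate is removed last.

Key step: step 4

Remark: 5 is drawn as the diketone but should exist mainly as its chelated enol; C1–C5 denote the pentanedione chain (C1 next to the dimethoxyphenyl ring), primed locants denote that ring, and C1, C2, C3 and C6' become C4, C3, C2 and C8a of the chromone.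

**Step 1**
Reactants: 1 3-(3-hydroxy-4-methoxyphenyl)propanoic acid
Product: 2 3-(3-acetoxy-4-methoxyphenyl)propanoic acid
Conditions: Ac2O (1.5 equiv), pyridine, 0 °C to rt; then H2O, rt
Reagents that add atoms: acetic anhydride, CC(=O)OC(C)=O
Why: Pyridine-promoted O-acetylation (nucleophilic acyl substitution) of the phenol is fast, and the aqueous quench returns any activated carboxyl group to the free acid, so only the aryl acetate is kept.

**Step 2**
Reactants: 2 3-(3-acetoxy-4-methoxyphenyl)propanoic acid
Product: 3 3-(3-acetoxy-4-methoxyphenyl)propanoyl chloride (used crude)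
Conditions: (COCl)2 (1.3 equiv), DMF (cat), CH2Cl2, 0 °C to rt; evaporate
Reagents that add atoms: oxalyl chloride, O=C(Cl)C(=O)Cl
Why: Vilsmeier-type activation by the chloroiminium salt from DMF and oxalyl chloride turns the acid into its chloride with only volatile by-products, and it leaves the aryl acetate and the aryl methyl ether untouched.

**Step 3**
Reactants: 3 3-(3-acetoxy-4-methoxyphenyl)propanoyl chloride; 4 3,4-dimethoxyacetophenone
Product: 5 5-(3-acetoxy-4-methoxyphenyl)-1-(3,4-dimethoxyphenyl)pentane-1,3-dione
Conditions: MgBr2·OEt2 (2.5 equiv), i-Pr2NEt (3 equiv), CH2Cl2, rt; 1 M HCl work-up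
Reagents that add atoms: none
Why: In this soft-enolisation C-acylation (a crossed Claisen-type condensation) MgBr2 acidifies the methyl ketone enough for the amine to form the magnesium enolate, which takes the far more electrophilic acid chloride at carbon and spares the aryl acetate that a lithium or sodium enolate protocol would cleave, while chelation of the product as its magnesium diketonate blocks a second acylation.

**Step 4**
Reactants: 5 5-(3-acetoxy-4-methoxyphenyl)-1-(3,4-dimethoxyphenyl)pentane-1,3-dione
Product: 9 2-[2-(3-acetoxy-4-methoxyphenyl)ethyl]-6,7-dimethoxychromen-4-one, via aryl trifluoroacetate 6 (not isolated), via hydroxyaryl diketone 7 (not isolated), via hemiketal 8 (not isolated)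
Conditions: [RuCl2(p-cymene)]2 (5 mol%), K2S2O8 (1.5 equiv), CF3CO2H/(CF3CO)2O 9:1, 70 °C, sealed tube; cool, filter off salts; then H2O, 50 °C
Reagents that add atoms: trifluoroacetic acid, OC(=O)C(F)(F)F (one of its oxygen atoms stays as O1)
Why: Proposed new method: In CF3CO2H the chloride ligands of [RuCl2(p-cymene)]2 should be exchanged for trifluoroacetate, the C1 carbonyl oxygen of 5 binds divalent ruthenium through its arene-side lone pair, carboxylate-assisted C–H cleavage at C6' gives a five-membered ruthenacycle, K2S2O8 raises it to tetravalent ruthenium, and C–O reductive elimination releases aryl trifluoroacetate 6 (bond C8a–O1) with return of divalent ruthenium. The closest known reaction types are the ketone-directed ortho C–H hydroxylation of simple aryl ketones with Pd(OAc)2 or [RuCl2(p-cymene)]2 and K2S2O8 in CF3CO2H/(CF3CO)2O and, for the second stage, the acid-catalysed cyclodehydration of 1-(2-hydroxyaryl)-1,3-diketones that ends a Baker–Venkataraman chromone synthesis; new is the use of an enolisable 1-aryl-1,3-diketone as the directing substrate and the telescoping of both events. Since 6 has no way to lose its acyl group in the anhydrous medium, it is deliberately parked there as an oxidation-resistant ester, and only after the persulfate has been filtered off does water free phenol 7, whose oxygen adds to the C3 carbonyl in a 6-exo-trig closure (bond O1–C2) to hemiketal 8, which loses water under acid catalysis to give the aromatic pyranone ring of 9. The step needs regioselectivity between the two C–H bonds ortho to the ketone, and sterics should secure it: C2' is wedged between the acyl group and the 3'-methoxy group, whereas C6', para to that methoxy group, is open, and oxygenation there maps onto the 6,7-dimethoxy pattern. It also needs chemoselectivity, which rests on the strong acid that keeps the diketone from sequestering the metal as an O,O-chelate, on persulfate being a poorer oxidant for the enolised C2 methylene than hypervalent iodine oxidants, and on the acetate, which lowers the electron density of the distal arene and leaves the two positions ortho to its side chain (both meta to methoxy) too poor to attack the C3 ketone in a competing indene-forming cyclodehydration. No stereocentre survives, since C2 of 8 is formed as a racemate and becomes trigonal on dehydration.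

**Step 5**
Reactants: 9 2-[2-(3-acetoxy-4-methoxyphenyl)ethyl]-6,7-dimethoxychromen-4-one
Product: 10 2-[2-(3-hydroxy-4-methoxyphenyl)ethyl]-6,7-dimethoxychromen-4-one
Conditions: K2CO3 (0.2 equiv), MeOH/THF, 0 °C to rt; aq NH4Cl
Reagents that add atoms: none
Why: Base-catalysed transesterification (Zemplén-type methanolysis) should cleave the activated aryl ester well before methoxide can add to C2 of the chromone, and the three aryl methyl ethers are inert.

**Compound list**

1 | 3-(3-hydroxy-4-methoxyphenyl)propanoic acid | COc1ccc(CCC(=O)O)cc1O | starting material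
2 | 3-(3-acetoxy-4-methoxyphenyl)propanoic acid | COc1ccc(CCC(=O)O)cc1OC(C)=O | intermediate
3 | 3-(3-acetoxy-4-methoxyphenyl)propanoyl chloride | COc1ccc(CCC(=O)Cl)cc1OC(C)=O | intermediate
4 | 3,4-dimethoxyacetophenone | CC(=O)c1ccc(OC)c(OC)c1 | starting material
5 | 5-(3-acetoxy-4-methoxyphenyl)-1-(3,4-dimethoxyphenyl)pentane-1,3-dione | COc1ccc(CCC(=O)CC(=O)c2ccc(OC)c(OC)c2)cc1OC(C)=O | intermediate
6 | 2-[5-(3-acetoxy-4-methoxyphenyl)-3-oxopentanoyl]-4,5-dimethoxyphenyl trifluoroacetate | COc1ccc(CCC(=O)CC(=O)c2cc(OC)c(OC)cc2OC(=O)C(F)(F)F)cc1OC(C)=O | intermediate (not isolated)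
7 | 5-(3-acetoxy-4-methoxyphenyl)-1-(2-hydroxy-4,5-dimethoxyphenyl)pentane-1,3-dione | COc1ccc(CCC(=O)CC(=O)c2cc(OC)c(OC)cc2O)cc1OC(C)=O | intermediate (not isolated)
8 | 2-[2-(3-acetoxy-4-methoxyphenyl)ethyl]-2-hydroxy-6,7-dimethoxychroman-4-one (racemic) | COc1ccc(CCC2(O)CC(=O)c3cc(OC)c(OC)cc3O2)cc1OC(C)=O | intermediate (not isolated)
9 | 2-[2-(3-acetoxy-4-methoxyphenyl)ethyl]-6,7-dimethoxychromen-4-one | COc1ccc(CCc2cc(=O)c3cc(OC)c(OC)cc3o2)cc1OC(C)=O | intermediate
10 | 2-[2-(3-hydroxy-4-methoxyphenyl)ethyl]-6,7-dimethoxychromen-4-one | COc1ccc(CCc2cc(=O)c3cc(OC)c(OC)cc3o2)cc1O | target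

Total step count: 5
Longest linear sequence: 5 steps (1 → 2 → 3 → 5 → 9 → 10)

**Steps most likely to fail**

**Step 4 (the proposed new method).**
- Possible failure: turnover may be lost because the enolised diketone ties up divalent ruthenium as an O,O-chelate. Sulfate radical anion formed on heating persulfate may oxidise the methoxyarenes or the enolised C2 position by single-electron transfer. Metalation may leak to C2'. Exchange of the acetate for trifluoroacetate in the medium would be harmless, since it only anticipates step 5.
- Fallback: this is known chemistry in which the phenolic oxygen is bought instead of installed. It sets out from 3 and comes back to the route at 7. Acid chloride 3 should O-acylate commercial 2-hydroxy-4,5-dimethoxyacetophenone F1 (pyridine, CH2Cl2, 0 °C) to give 2-acetyl-4,5-dimethoxyphenyl 3-(3-acetoxy-4-methoxyphenyl)propanoate F2. A Baker–Venkataraman rearrangement (LiN(SiMe3)2, THF, −78 to −20 °C) then moves the acyl group from oxygen to the enolate carbon through a six-membered transition state and gives 7. Aqueous CF3CO2H closes 7 to 9 as in the second stage of step 4. Any acetate lost to the amide base would only lead to 10 one step early.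

**Step 3.**
- Possible failure: the amine may dehydrochlorinate the acid chloride to a ketene that dimerises. O-acylation may occur in place of C-acylation. Acetyl may transfer from the aryl acetate to the enolate.
- Fallback: a hard-enolate crossed Claisen condensation on a base-stable ether, followed by protecting-group exchange. It sets out from 1 (with 4) and comes back at 5. Double benzylation of 1 (BnBr, K2CO3, DMF) should give benzyl 3-(3-benzyloxy-4-methoxyphenyl)propanoate F3. The lithium enolate of 4 (LiN(SiMe3)2, 2.2 equiv, THF, −78 °C to rt) condenses with F3 to give 5-(3-benzyloxy-4-methoxyphenyl)-1-(3,4-dimethoxyphenyl)pentane-1,3-dione F4. Hydrogenolysis (H2, 1 atm, Pd/C, EtOAc) frees 5-(3-hydroxy-4-methoxyphenyl)-1-(3,4-dimethoxyphenyl)pentane-1,3-dione F5. Ac2O (1.1 equiv) in pyridine at 0 °C then acetylates the phenol faster than the chelated enol and gives 5.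

**Step 5.**
- Possible failure: methoxide may add in conjugate fashion to C2 and open the pyranone ring. Alternatively, the side-chain CH2 next to C2 may be deprotonated and condense.
- Fallback: the order is changed so that no base meets the chromone, and a transient protecting group replaces the acetate. It sets out from 5 and comes back at 10. The acetate is removed at the diketone stage (K2CO3, MeOH, rt), where the diketone is shielded as its enolate, to give phenol diketone F5. In the medium of step 4, (CF3CO)2O should at once convert F5 into 5-[5-(3,4-dimethoxyphenyl)-3,5-dioxopentyl]-2-methoxyphenyl trifluoroacetate F6, whose ester takes over the deactivating role of the acetate. C–H oxygenation gives the bis(trifluoroacetate) F7. The water stage cleaves both esters to 1-(2-hydroxy-4,5-dimethoxyphenyl)-5-(3-hydroxy-4-methoxyphenyl)pentane-1,3-dione F8. F8 closes through 2-hydroxy-2-[2-(3-hydroxy-4-methoxyphenyl)ethyl]-6,7-dimethoxychroman-4-one F9 and loses water to give 10 directly.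

**Further compounds**

F1 | step 4 | 2-hydroxy-4,5-dimethoxyacetophenone (bought in) | CC(=O)c1cc(OC)c(OC)cc1O
F2 | step 4 | 2-acetyl-4,5-dimethoxyphenyl 3-(3-acetoxy-4-methoxyphenyl)propanoate | COc1ccc(CCC(=O)Oc2cc(OC)c(OC)cc2C(C)=O)cc1OC(C)=O
F3 | step 3 | benzyl 3-(3-benzyloxy-4-methoxyphenyl)propanoate | COc1ccc(CCC(=O)OCc2ccccc2)cc1OCc1ccccc1
F4 | step 3 | 5-(3-benzyloxy-4-methoxyphenyl)-1-(3,4-dimethoxyphenyl)pentane-1,3-dione | COc1ccc(CCC(=O)CC(=O)c2ccc(OC)c(OC)c2)cc1OCc1ccccc1
F5 | step 3 | 5-(3-hydroxy-4-methoxyphenyl)-1-(3,4-dimethoxyphenyl)pentane-1,3-dione | COc1ccc(CCC(=O)CC(=O)c2ccc(OC)c(OC)c2)cc1O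
F6 | step 5 | 5-[5-(3,4-dimethoxyphenyl)-3,5-dioxopentyl]-2-methoxyphenyl trifluoroacetate | COc1ccc(CCC(=O)CC(=O)c2ccc(OC)c(OC)c2)cc1OC(=O)C(F)(F)F
F7 | step 5 | 4,5-dimethoxy-2-{5-[4-methoxy-3-(trifluoroacetoxy)phenyl]-3-oxopentanoyl}phenyl trifluoroacetate | COc1ccc(CCC(=O)CC(=O)c2cc(OC)c(OC)cc2OC(=O)C(F)(F)F)cc1OC(=O)C(F)(F)F
F8 | step 5 | 1-(2-hydroxy-4,5-dimethoxyphenyl)-5-(3-hydroxy-4-methoxyphenyl)pentane-1,3-dione | COc1ccc(CCC(=O)CC(=O)c2cc(OC)c(OC)cc2O)cc1O
F9 | step 5 | 2-hydroxy-2-[2-(3-hydroxy-4-methoxyphenyl)ethyl]-6,7-dimethoxychroman-4-one (racemic) | COc1ccc(CCC2(O)CC(=O)c3cc(OC)c(OC)cc3O2)cc1O
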